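## The problem

The target 15, 4-[(2,4-dihydroxy-6-pentylbenzoyl)oxy]-2-methoxy-6-pentylbenzoic acid, is a depside. Two pentyl-bearing benzene rings are held together only by an aryl ester that runs from the carboxyl carbon on C1 of ring A (the 2,4-dihydroxy-6-pentylbenzoyl ring) to O4 of ring B (the 2-methoxy-6-pentylbenzoic acid ring). No ring has to be built and there is no stereocentre or stable stereogenic axis, so the task is one of regiochemistry and chemoselectivity only. The ester carbonyl carbon lies between the pentyl chain on C6 and the oxygen on C2 of ring A, so attack of a phenol at this carbon is slow; the free carboxyl on C1 of ring B is shielded in the same way by methoxy and pentyl. Four oxygen functions must end up different: two free phenols on ring A, a methyl ether on O2 and an acyl group on O4 of ring B, and one carboxyl esterified while the other stays free. The aryl ester is opened by hydroxide, alkoxides and amines, the methyl ether ortho to a carbonyl is lost to boron trihalides, and 2-hydroxybenzoic acids of this type decarboxylate on heating, so the closing steps must be mild and non-basic. The feature that can be exploited is that C4 of ring B, the carbon that carries the ester oxygen, is the only carbon of that ring whose two neighbours (C3 and C5) bear hydrogen, while the carboxylate oxygens of ring A lie outside the two ortho groups that block the carbonyl carbon. The ester can therefore be made by joining oxygen to C4 rather than by joining the acyl carbon to oxygen.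

## Retrosynthesis

**15 from 14.** The last operation should only remove protecting groups and must not be basic. Cutting the two phenol O–CH2 bonds and the carboxyl O–C(CH3)3 bond leads to 14, in which both ring A hydroxyls are methoxymethyl ethers and the ring B carboxyl is a tert-butyl ester, so one acid treatment removes all three. Benzyl ethers with a benzyl ester and a final hydrogenolysis would be equally mild, but a benzyl ester brings a second arene with unhindered C–H bonds, which would spoil the borylation planned for ring B. The forward step only requires that a hindered aryl benzoate survive anhydrous acid at room temperature.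

**14 from 5 and 13.** The bond cut is O–C4 of ring B, not the acyl–oxygen bond.
- The acyl–oxygen cut would need a ring B phenol in which O2 is methylated and O4 is free, which means telling two hydroxyls apart, and then an acyl substitution at a carbon flanked by two ortho groups.
- With the O–C4 cut the ester oxygen belongs to the acid 5, ring B needs only boron at C4 (boronic acid 13), and the bond forms at an oxygen and an aryl carbon that are both unhindered.
- The precursors are two monocyclic fragments of similar size, each three operations from a purchasable compound.
- The forward reaction is a copper-mediated oxidative coupling of a carboxylic acid with an arylboronic acid (Chan–Lam type). It must favour the carboxylate over water and must leave the acetal and tert-butyl ester groups alone.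

**13 from 10 and 11.** The C4–B bond is cut. C4 is meta to both methoxy and pentyl, so electrophilic halogenation of 10 would go to C3 or C5 and a halide for a Miyaura borylation is not directly available. Iridium-catalysed C–H borylation with 11 is governed by sterics and should pick the one C–H without an ortho neighbour. The precursor 10 has no function at C4 at all. The forward step requires an ester free of arene C–H bonds (hence tert-butyl) and a hydrolysis of the pinacol ester 12 in the same flask that spares this ester.

**10 from 7 and 8, and 7 from 6.** The pentyl chain is cut between its first and second carbons, giving the benzylic anion 9 of toluate 7 and 1-iodobutane 8. The alternative, an sp2–sp3 cross-coupling of a pentyl metal with a 2-halo-6-methoxybenzoate at a hindered position, is less direct. The acid 6 is purchasable with methoxy and carboxyl already in place. The tert-butyl ester, put on at the carboxylate oxygen, serves three purposes: it hinders self-condensation of the anion, it is silent in the borylation, and it leaves with acid at the end.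

**5 from 4, 3 and 1.** The bond from C1 of ring A to the carboxyl carbon is traced back to a formyl group on olivetol 1. Direct carboxylation of 1 would give the free hydroxy acid, and etherification of its phenols would also esterify the carboxyl. At the aldehyde level (3) the phenols can be protected (4) without a carboxyl present, and a chlorite oxidation then gives 5. The forward steps require formylation beside the pentyl chain rather than between the hydroxyls, etherification of the hydrogen-bonded 2-hydroxyl, and an oxidation that does not chlorinate the electron-rich ring.

## Roads not taken

**Alternative 1:** Ring A built last by a Diels–Alder addition.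
- Cut: bonds C1–C2 and C5–C6 of ring A.
- Forward: phenol A1 (benzyl 4-hydroxy-2-methoxy-6-pentylbenzoate) is acylated to the oct-2-ynoate A2. A2 is heated with diene A3 (1-methoxy-1,3-bis(trimethylsilyloxy)buta-1,3-diene). Cycloaddition with the CH2 terminus of A3 on the pentyl-bearing alkyne carbon, loss of methanol and desilylation give resorcylate A4, and hydrogenolysis of the benzyl ester gives 15.
- Merits: the ester is made while its acyl carbon is still unhindered, ring A arrives with free hydroxyls and needs no protection, and the last step is a neutral hydrogenolysis.
- Weak points: a 3-alkylpropiolate with one activating group is a sluggish dienophile, and the heat it needs conflicts with the lability of A3. A2 is an activated aryl ester that the ketene acetal carbon of A3 can acylate or add to without ring closure, so chemoselectivity is not secured. A1 presupposes a ring B whose two oxygens have been differentiated, which costs several steps.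
- Comparison: this road is better in protecting-group economy on ring A and in the mildness of the last step. The chosen plan sets against it a ring B fragment that never needs a free phenol, because O4 comes from acid 5, and reaction types that are all established and run at or below 80 °C.

**Alternative 2:** Three-component aryloxycarbonylation.
- Cut: both bonds of the ester carbonyl carbon, to C1 of ring A and to O4 of ring B.
- Forward: iodide A5 (1,5-bis(benzyloxy)-2-iodo-3-pentylbenzene), CO and phenol A1 are combined under Pd(OAc)2, Xantphos and triethylamine to give the tribenzyl depside A6. One hydrogenolysis then removes all three benzyl groups.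
- Merits: no ring A carboxylic acid is needed, A5 should be two steps from 1, the coupling is convergent, and the global deprotection is neutral and releases only toluene.
- Weak points: oxidative addition of zerovalent palladium into an electron-rich iodide with two ortho substituents is slow. The resulting acyl palladium is as crowded as the carbonyl the plan tries to avoid, and phenoxides are poor partners in carbonylative esterification, so hydrodehalogenation can take over. A1 is again required, and CO must be handled under pressure.
- Comparison: this road is shorter on the ring A side and has the cleaner ending. The chosen plan sets against it a bond formation in which the hindrance of ring A plays no part, and a ring B made in three operations without phenol differentiation.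

**Alternative 3:** Ring B carboxyl from CO2 at the end.
- Cut: the bond from C1 of ring B to its carboxyl carbon.
- Forward: the iodo depside A8 (4-iodo-3-methoxy-5-pentylphenyl 2,4-bis(benzyloxy)-6-pentylbenzoate) undergoes iodine–magnesium exchange with iPrMgCl·LiCl, and the arylmagnesium is quenched with CO2 to give acid A9. Hydrogenolysis then gives 15.
- Merits: the ring B carboxyl needs no protecting group, carboxylation of an arylmagnesium is reliable once it is formed, and the ending is neutral.
- Weak points: A8 must itself be made by acylating iodophenol A7 (4-iodo-3-methoxy-5-pentylphenol) at the crowded ring A carbonyl, so the central problem is only moved. A7 needs a selective monomethylation of 1 and an iodination among three activated positions. The exchange on an electron-rich iodide flanked by methoxy and pentyl is slow, and an aryl ester is present throughout as an electrophile.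
- Comparison: this road is better in that ring B carries no ester protecting group and sees no acid. The chosen plan sets against it a regiochemistry on ring B fixed by sterically controlled C–H borylation and a coupling that does not depend on reactivity at the hindered carbonyl.

Key step: step 7

## Route

Remark: 15 has no stereocentre, so no configuration has to be set and no SMILES string below carries a stereodescriptor.

Step 1
Reactants: 1 olivetol (5-pentylbenzene-1,3-diol)
Product: 3 2,4-dihydroxy-6-pentylbenzaldehyde, via aryl iminium chloride 2 (not isolated)
Conditions: POCl3, DMF, 0 °C to rt; then H2O, 50 °C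
Reagents that add atoms: N,N-dimethylformamide CN(C)C=O; water O
Why: Vilsmeier–Haack formylation; the chloroiminium ion from POCl3 and DMF should attack the ring carbon ortho to one hydroxyl and para to the other (two equivalent sites beside the pentyl chain) in preference to the carbon between the hydroxyls, and water hydrolyses iminium salt 2 to the aldehyde.

Step 2
Reactants: 3 2,4-dihydroxy-6-pentylbenzaldehyde
Product: 4 2,4-bis(methoxymethoxy)-6-pentylbenzaldehyde
Conditions: NaH, DMF, 0 °C; then MOMCl, 0 °C to rt
Reagents that add atoms: chloromethyl methyl ether COCCl
Why: O-alkylation of the sodium phenoxides with chloromethyl methyl ether (Williamson type, through the oxocarbenium ion); full deprotonation with NaH is chosen so that the hydrogen-bonded 2-hydroxyl is etherified as well as the 4-hydroxyl.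

Step 3
Reactants: 4 2,4-bis(methoxymethoxy)-6-pentylbenzaldehyde
Product: 5 2,4-bis(methoxymethoxy)-6-pentylbenzoic acid
Conditions: NaClO2, NaH2PO4, 2-methyl-2-butene, t-BuOH/H2O, rt; work-up at pH 4
Reagents that add atoms: sodium chlorite [Na+].[O-]Cl=O
Why: Pinnick oxidation; chlorous acid adds to the aldehyde and fragments to the acid and HOCl, which 2-methyl-2-butene removes before it can chlorinate the electron-rich ring, and the phosphate buffer should leave the methoxymethyl ethers intact.

Step 4
Reactants: 6 2-methoxy-6-methylbenzoic acid
Product: 7 tert-butyl 2-methoxy-6-methylbenzoate
Conditions: tert-butyl 2,2,2-trichloroacetimidate, CH2Cl2/cyclohexane, rt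
Reagents that add atoms: tert-butyl 2,2,2-trichloroacetimidate CC(C)(C)OC(=N)C(Cl)(Cl)Cl
Why: Esterification with a trichloroacetimidate; the acid protonates the imidate and the carboxylate oxygen takes up the tert-butyl cation, so the carbonyl carbon between two ortho groups is never attacked.

Step 5
Reactants: 7 tert-butyl 2-methoxy-6-methylbenzoate; 8 1-iodobutane
Product: 10 tert-butyl 2-methoxy-6-pentylbenzoate, via benzylic lithium species 9 (not isolated)
Conditions: LiN(iPr)2, THF, −78 °C; then 8, −78 °C to 0 °C
Reagents that add atoms: none
Why: Lateral (benzylic) lithiation of an ortho-toluate followed by SN2 alkylation; LiN(iPr)2 removes a methyl proton to give the ester-stabilised anion 9, the bulky tert-butyl ester should suppress Claisen-type self-condensation, and the primary iodide 8 alkylates at the benzylic carbon.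

Step 6
Reactants: 10 tert-butyl 2-methoxy-6-pentylbenzoate; 11 bis(pinacolato)diboron
Product: 13 [4-(tert-butoxycarbonyl)-3-methoxy-5-pentylphenyl]boronic acid, via pinacol boronate 12 (not isolated)
Conditions: [Ir(OMe)(cod)]2 (1.5 mol%), 4,4'-di-tert-butyl-2,2'-bipyridine (3 mol%), 11 (0.6 equiv), THF, 80 °C; then NaIO4, NH4OAc, THF/H2O, rt
Reagents that add atoms: water O
Why: Iridium-catalysed aromatic C–H borylation followed by oxidative hydrolysis of the pinacol ester; the trivalent iridium tris(boryl) species reacts only at C–H bonds without an ortho substituent, and in 10 only C4–H qualifies (C3–H lies beside methoxy, C5–H beside pentyl), while NaIO4 cleaves the released pinacol to acetone and so drives the hydrolysis of 12 at near-neutral pH, which the tert-butyl ester tolerates.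

Step 7
Reactants: 5 2,4-bis(methoxymethoxy)-6-pentylbenzoic acid; 13 [4-(tert-butoxycarbonyl)-3-methoxy-5-pentylphenyl]boronic acid
Product: 14 tert-butyl 4-[2,4-bis(methoxymethoxy)-6-pentylbenzoyloxy]-2-methoxy-6-pentylbenzoate
Conditions: Cu(OTf)2 (40 mol%), pyridine (3 equiv), 4 Å molecular sieves, EtOAc, dry air, 50 °C; 5 (2 equiv)
Reagents that add atoms: none
Why: Chan–Lam oxidative coupling in its carboxylate variant, the closest known reaction type being the copper-promoted esterification of benzoic acids with arylboronic acids under air. Pyridine deprotonates 5 and the carboxylate displaces triflate on divalent copper; aryl transfer from the boron of 13 gives a divalent aryl copper carboxylate, which is oxidised to the trivalent state, and C–O reductive elimination releases 14 and monovalent copper, which air returns to the divalent state. The new bond joins a carboxylate oxygen, one atom removed from the crowded ring A carbonyl carbon, to C4 of ring B, which has hydrogen on both sides, so neither partner meets the hindrance that slows acyl substitution here. No ring closes and no stereocentre is formed. The step needs chemoselectivity for the carboxylate over other oxygen nucleophiles and over loss of boron: both ring A phenols are masked as methoxymethyl ethers, triflate is used so that no second carboxylate such as acetate competes for the aryl group, molecular sieves keep out the water that would lead to the phenol, and the twofold excess of 5 (recoverable by bicarbonate extraction) keeps copper loaded with the wanted carboxylate. Pyridine also buffers the triflic acid equivalent so that the methoxymethyl ethers and the tert-butyl ester should survive. The site of the C–O bond is fixed by the boron placed in step 6.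

Step 8
Reactants: 14 tert-butyl 4-[2,4-bis(methoxymethoxy)-6-pentylbenzoyloxy]-2-methoxy-6-pentylbenzoate
Product: 15 4-[(2,4-dihydroxy-6-pentylbenzoyl)oxy]-2-methoxy-6-pentylbenzoic acid
Conditions: CF3CO2H/CH2Cl2 (1:4), 0 °C to rt; aqueous work-up
Reagents that add atoms: none
Why: Acidolysis of acetal and tert-butyl ester protecting groups; each methoxymethyl ether is protonated and leaves as a methoxymethyl cation that ends as formaldehyde and methanol on work-up, the tert-butyl ester loses 2-methylpropene by an E1 path, and the aryl ester should persist because no nucleophile is present and its carbonyl is hindered, while ring A is deactivated toward the cations by its carbonyl group.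

## Compound list

1 | olivetol (5-pentylbenzene-1,3-diol) | CCCCCc1cc(O)cc(O)c1 | starting material
2 | [(2,4-dihydroxy-6-pentylphenyl)methylidene]dimethylammonium chloride (aryl iminium chloride) | CCCCCc1cc(O)cc(O)c1C=[N+](C)C.[Cl-] | intermediate
3 | 2,4-dihydroxy-6-pentylbenzaldehyde | CCCCCc1cc(O)cc(O)c1C=O | intermediate
4 | 2,4-bis(methoxymethoxy)-6-pentylbenzaldehyde | CCCCCc1cc(OCOC)cc(OCOC)c1C=O | intermediate
5 | 2,4-bis(methoxymethoxy)-6-pentylbenzoic acid | CCCCCc1cc(OCOC)cc(OCOC)c1C(=O)O | intermediate
6 | 2-methoxy-6-methylbenzoic acid | COc1cccc(C)c1C(=O)O | starting material
7 | tert-butyl 2-methoxy-6-methylbenzoate | COc1cccc(C)c1C(=O)OC(C)(C)C | intermediate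
8 | 1-iodobutane | CCCCI | starting material
9 | tert-butyl 2-(lithiomethyl)-6-methoxybenzoate (benzylic lithium species) | [Li]Cc1cccc(OC)c1C(=O)OC(C)(C)C | intermediate
10 | tert-butyl 2-methoxy-6-pentylbenzoate | CCCCCc1cccc(OC)c1C(=O)OC(C)(C)C | intermediate
11 | bis(pinacolato)diboron | CC1(C)OB(OC1(C)C)B1OC(C)(C)C(C)(C)O1 | starting material
12 | tert-butyl 2-methoxy-6-pentyl-4-(4,4,5,5-tetramethyl-1,3,2-dioxaborolan-2-yl)benzoate (pinacol boronate) | CCCCCc1cc(B2OC(C)(C)C(C)(C)O2)cc(OC)c1C(=O)OC(C)(C)C | intermediate
13 | [4-(tert-butoxycarbonyl)-3-methoxy-5-pentylphenyl]boronic acid | CCCCCc1cc(B(O)O)cc(OC)c1C(=O)OC(C)(C)C | intermediate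
14 | tert-butyl 4-[2,4-bis(methoxymethoxy)-6-pentylbenzoyloxy]-2-methoxy-6-pentylbenzoate | CCCCCc1cc(OCOC)cc(OCOC)c1C(=O)Oc1cc(CCCCC)c(C(=O)OC(C)(C)C)c(OC)c1 | intermediate
15 | 4-[(2,4-dihydroxy-6-pentylbenzoyl)oxy]-2-methoxy-6-pentylbenzoic acid (CNP0244992.0) | CCCCCc1cc(O)cc(O)c1C(=O)Oc1cc(CCCCC)c(C(=O)O)c(OC)c1 | target

## Step count and risks

Total step count: 8. Longest linear sequence: 5 steps (1 → 3 → 4 → 5 → 14 → 15, or equally 6 → 7 → 10 → 13 → 14 → 15).

**Step 7 (key step).** The aryl copper intermediate may be consumed by protodeboronation, hydroxylation or homocoupling faster than the carboxylate is transferred, because a carboxylate is a weaker partner than a phenol or an amine in this coupling. Insufficient buffering of the Lewis-acidic copper triflate could also start to strip a methoxymethyl group. The fallback gives up O-arylation for acyl transfer; it sets out from 13 and 5 and returns to the route at 14. Boronic acid 13 is oxidised with H2O2 and NaOH in THF at 0 °C to tert-butyl 4-hydroxy-2-methoxy-6-pentylbenzoate F1. F1 is then acylated with acid 5 by carbodiimide activation (EDC·HCl, DMAP, CH2Cl2, rt) in a Steglich esterification, which is slower at this hindered carbonyl but established for depsides, to give 14.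

**Step 8.** The methoxymethyl and tert-butyl cations set free may be captured by the liberated resorcinol ring (C3 or C5 of ring A), and long exposure to acid may begin to cleave the depside ester. The fallback changes the protecting groups on ring A so that the phenols are released by hydrogenolysis, with no electrophile present; it sets out from 3 and returns at 15.
- Aldehyde 3 is benzylated (benzyl bromide, K2CO3, DMF) to 2,4-bis(benzyloxy)-6-pentylbenzaldehyde F2.
- F2 is oxidised as in step 3 to 2,4-bis(benzyloxy)-6-pentylbenzoic acid F3.
- F3 is coupled with 13 under the conditions of step 7 to give tert-butyl 4-[2,4-bis(benzyloxy)-6-pentylbenzoyloxy]-2-methoxy-6-pentylbenzoate F4.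
- CF3CO2H in CH2Cl2 removes the tert-butyl ester to give 4-[2,4-bis(benzyloxy)-6-pentylbenzoyloxy]-2-methoxy-6-pentylbenzoic acid F5, the same compound as A9 of Alternative 3.
- H2 over Pd/C in ethyl acetate then gives 15.

**Step 6.** Oxidative cleavage of the pinacol unit may stay incomplete, the boronic acid may be lost on purification from iridium and boron residues, and a little borylation beside the methoxy group (C3) cannot be excluded. The fallback separates the two operations and purifies through a crystalline derivative; it sets out from 10 and returns at 13. After the borylation, pinacol boronate 12 is isolated by chromatography and stirred with diethanolamine in ether. The zwitterionic adduct tert-butyl 4-(1,3,6,2-dioxazaborocan-2-yl)-2-methoxy-6-pentylbenzoate F6 should precipitate and is filtered. Brief biphasic hydrolysis of F6 with dilute aqueous HCl and ether then releases 13.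

**Step 5.** The benzylic anion 9 may add to the ester of unreacted 7 (self-condensation), or the product may be deprotonated and alkylated a second time. The fallback alkylates the carboxylate dianion, whose carbonyl cannot be attacked, and esterifies afterwards; it sets out from 6 and 8 and returns at 10. Acid 6 is treated with 2.2 equivalents of LiN(iPr)2 in THF (−78 °C to 0 °C) to give lithium 2-(lithiomethyl)-6-methoxybenzoate F7. F7 is alkylated with 8 to 2-methoxy-6-pentylbenzoic acid F8 after acidic work-up, and F8 is converted with tert-butyl 2,2,2-trichloroacetimidate, as in step 4, into 10.

## Further compounds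

F1 | step 7 | tert-butyl 4-hydroxy-2-methoxy-6-pentylbenzoate | CCCCCc1cc(O)cc(OC)c1C(=O)OC(C)(C)C
F2 | step 8 | 2,4-bis(benzyloxy)-6-pentylbenzaldehyde | CCCCCc1cc(OCc2ccccc2)cc(OCc2ccccc2)c1C=O
F3 | step 8 | 2,4-bis(benzyloxy)-6-pentylbenzoic acid | CCCCCc1cc(OCc2ccccc2)cc(OCc2ccccc2)c1C(=O)O
F4 | step 8 | tert-butyl 4-[2,4-bis(benzyloxy)-6-pentylbenzoyloxy]-2-methoxy-6-pentylbenzoate | CCCCCc1cc(OCc2ccccc2)cc(OCc2ccccc2)c1C(=O)Oc1cc(CCCCC)c(C(=O)OC(C)(C)C)c(OC)c1
F5 | step 8 | 4-[2,4-bis(benzyloxy)-6-pentylbenzoyloxy]-2-methoxy-6-pentylbenzoic acid | CCCCCc1cc(OCc2ccccc2)cc(OCc2ccccc2)c1C(=O)Oc1cc(CCCCC)c(C(=O)O)c(OC)c1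
F6 | step 6 | tert-butyl 4-(1,3,6,2-dioxazaborocan-2-yl)-2-methoxy-6-pentylbenzoate (diethanolamine adduct) | CCCCCc1cc([B-]23OCC[NH+]2CCO3)cc(OC)c1C(=O)OC(C)(C)C
F7 | step 5 | lithium 2-(lithiomethyl)-6-methoxybenzoate | [Li]Cc1cccc(OC)c1C(=O)O[Li]
F8 | step 5 | 2-methoxy-6-pentylbenzoic acid | CCCCCc1cccc(OC)c1C(=O)O
A1 | alternative 1 | benzyl 4-hydroxy-2-methoxy-6-pentylbenzoate | CCCCCc1cc(O)cc(OC)c1C(=O)OCc1ccccc1
A2 | alternative 1 | benzyl 2-methoxy-4-(oct-2-ynoyloxy)-6-pentylbenzoate | CCCCCC#CC(=O)Oc1cc(CCCCC)c(C(=O)OCc2ccccc2)c(OC)c1
A3 | alternative 1 | 1-methoxy-1,3-bis(trimethylsilyloxy)buta-1,3-diene | COC(O[Si](C)(C)C)=CC(=C)O[Si](C)(C)C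
A4 | alternative 1 | benzyl 4-(2,4-dihydroxy-6-pentylbenzoyloxy)-2-methoxy-6-pentylbenzoate | CCCCCc1cc(O)cc(O)c1C(=O)Oc1cc(CCCCC)c(C(=O)OCc2ccccc2)c(OC)c1
A5 | alternative 2 | 1,5-bis(benzyloxy)-2-iodo-3-pentylbenzene | CCCCCc1cc(OCc2ccccc2)cc(OCc2ccccc2)c1I
A6 | alternative 2 | benzyl 4-[2,4-bis(benzyloxy)-6-pentylbenzoyloxy]-2-methoxy-6-pentylbenzoate | CCCCCc1cc(OCc2ccccc2)cc(OCc2ccccc2)c1C(=O)Oc1cc(CCCCC)c(C(=O)OCc2ccccc2)c(OC)c1
A7 | alternative 3 | 4-iodo-3-methoxy-5-pentylphenol | CCCCCc1cc(O)cc(OC)c1I
A8 | alternative 3 | 4-iodo-3-methoxy-5-pentylphenyl 2,4-bis(benzyloxy)-6-pentylbenzoate | CCCCCc1cc(OCc2ccccc2)cc(OCc2ccccc2)c1C(=O)Oc1cc(CCCCC)c(I)c(OC)c1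
A9 | alternative 3 | 4-[2,4-bis(benzyloxy)-6-pentylbenzoyloxy]-2-methoxy-6-pentylbenzoic acid | CCCCCc1cc(OCc2ccccc2)cc(OCc2ccccc2)c1C(=O)Oc1cc(CCCCC)c(C(=O)O)c(OC)c1
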